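**Retrosynthetic overview**

1. The last disconnection removes the phenol protecting groups (ring-C benzyl ether, ring-A catechol diphenylmethylene ketal), both cleavable by neutral hydrogenolysis.
2. The key disconnection is the bond from the ring-A carbon (para to the central oxygen of the 1,2,3-trioxygenated ring) to the carbinol carbon. Forward, an acyclic, achiral aryl iodide/arylacetaldehyde is closed by a catalytic enantioselective Ni/Cr aryl–aldehyde addition that forms the 18-membered ring, the C–OH group and the (S) centre in one operation.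
3. Enabling feature: the Ar–CH(OH)–CH2–Ar′ unit. Its carbinol carbon sits on a ring-A carbon flanked by two ring C–H positions (an unhindered aryl–metal site), its CH2 leads to the meta-substituted ring D (a plain arylacetaldehyde), and the two diaryl ether oxygens plus the CH2CH2 bridge are three ready-made tethers between the reacting ends.
4. The seco compound comes from a Wittig/diimide union (CH2CH2 bridge of rings B and C) of an A–O–B phosphonium salt and a C–O–D aldehyde; each diaryl ether is made by SNAr on a fluorobenzaldehyde.
5. Ring order: the four benzene rings are bought; a temporary 1,3-dioxole is fused to ring A (step 2); the 18-membered macrocycle is closed (step 12); the dioxole is opened (step 13).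

Key step: step 12

Assumption: the carbinol centre of the target is (S), which requires aryl delivery to the Re face of the aldehyde; the sense of induction of the chiral Cr ligand in aryl transfer is taken to follow that in alkenyl transfer, and the ligand antipode (from L- or D-valinol) is to be fixed on the first run by Mosher ester analysis.

**Route**

Step 1
Reactants: 1 5-iodo-1,2,3-trimethoxybenzene
Product: 2 5-iodobenzene-1,2,3-triol
Conditions: BBr3 (4 equiv), CH2Cl2, −78 °C to rt; H2O quench; kept under argon
Reagents that add atoms: none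
Why: BBr3 ether cleavage should remove all three aryl methyl groups as bromomethane while the aryl iodide is inert at low temperature.

Step 2
Reactants: 2 5-iodobenzene-1,2,3-triol
Product: 3 6-iodo-2,2-diphenyl-1,3-benzodioxol-4-ol
Conditions: Ph2CCl2 (1.1 equiv), K2CO3, MeCN, rt, argon
Reagents that add atoms: dichlorodiphenylmethane, ClC(Cl)(c1ccccc1)c1ccccc1
Why: Ketalisation by double O-alkylation with a gem-dichloride can bridge only two vicinal oxygens as a five-membered dioxole, and because the triol is symmetric one product with one free outer hydroxyl should result.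

Step 3
Reactants: 3 6-iodo-2,2-diphenyl-1,3-benzodioxol-4-ol; 4 4-fluorobenzaldehyde
Product: 5 4-[(6-iodo-2,2-diphenyl-1,3-benzodioxol-4-yl)oxy]benzaldehyde
Conditions: K2CO3, DMF, 110 °C
Reagents that add atoms: none
Why: SNAr (addition–elimination) should occur only at the C–F bond activated by the para formyl group, the iodide on the electron-rich ring being unactivated.

Step 4
Reactants: 5 4-[(6-iodo-2,2-diphenyl-1,3-benzodioxol-4-yl)oxy]benzaldehyde
Product: 6 {4-[(6-iodo-2,2-diphenyl-1,3-benzodioxol-4-yl)oxy]phenyl}methanol
Conditions: NaBH4, THF/MeOH, 0 °C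
Reagents that add atoms: none
Why: Borohydride reduction of the aldehyde is chemoselective and leaves the aryl iodide and the ketal untouched.

Step 5
Reactants: 6 {4-[(6-iodo-2,2-diphenyl-1,3-benzodioxol-4-yl)oxy]phenyl}methanol
Product: 7 4-[4-(bromomethyl)phenoxy]-6-iodo-2,2-diphenyl-1,3-benzodioxole
Conditions: CBr4, PPh3, CH2Cl2, 0 °C
Reagents that add atoms: carbon tetrabromide, BrC(Br)(Br)Br
Why: The Appel reaction converts the benzylic alcohol into the bromide under neutral conditions that spare the acid-labile ketal.

Step 6
Reactants: 7 4-[4-(bromomethyl)phenoxy]-6-iodo-2,2-diphenyl-1,3-benzodioxole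
Product: 8 {4-[(6-iodo-2,2-diphenyl-1,3-benzodioxol-4-yl)oxy]benzyl}triphenylphosphonium bromide
Conditions: PPh3, toluene, reflux
Reagents that add atoms: triphenylphosphine, c1ccccc1P(c1ccccc1)c1ccccc1
Why: SN2 quaternisation of triphenylphosphine by the benzylic bromide should give the Wittig salt, the aryl iodide being unreactive without a metal catalyst.

Step 7
Reactants: 9 2-fluoro-3-hydroxybenzaldehyde
Product: 10 3-(benzyloxy)-2-fluorobenzaldehyde
Conditions: BnBr, K2CO3, DMF, rt
Reagents that add atoms: benzyl bromide, BrCc1ccccc1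
Why: Williamson etherification of the phenoxide installs a protecting group that leaves in the final hydrogenolysis.

Step 8
Reactants: 10 3-(benzyloxy)-2-fluorobenzaldehyde; 11 2-(3-hydroxyphenyl)ethanol
Product: 12 3-(benzyloxy)-2-[3-(2-hydroxyethyl)phenoxy]benzaldehyde
Conditions: K2CO3, DMF, 110 °C
Reagents that add atoms: none
Why: SNAr at the C–F bond activated by the ortho formyl group should be phenol-selective, because carbonate deprotonates the phenol of 11 but not its primary alcohol.

Step 9
Reactants: 8 {4-[(6-iodo-2,2-diphenyl-1,3-benzodioxol-4-yl)oxy]benzyl}triphenylphosphonium bromide; 12 3-(benzyloxy)-2-[3-(2-hydroxyethyl)phenoxy]benzaldehyde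
Product: 14 stilbene alcohol (E/Z mixture), via phosphorus ylide 13 (not isolated)
Conditions: K2CO3, 18-crown-6 (cat.), CH2Cl2, reflux
Reagents that add atoms: none
Why: Wittig olefination with a semi-stabilised benzylic ylide under carbonate/crown-ether conditions tolerates the free alcohol, and the E/Z mixture is of no consequence because the alkene is saturated next.

Step 10
Reactants: 14 stilbene alcohol (E/Z mixture)
Product: 15 2-{3-[2-(benzyloxy)-6-(2-{4-[(6-iodo-2,2-diphenyl-1,3-benzodioxol-4-yl)oxy]phenyl}ethyl)phenoxy]phenyl}ethanol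
Conditions: TsNHNH2 (excess, in portions), NaOAc, DME/H2O, reflux
Reagents that add atoms: none
Why: Diimide reduction transfers H2 concertedly to the C=C bond only, so the aryl iodide, the benzyl ether and the diphenylmethylene ketal, all at risk under Pd/H2, should survive.

Step 11
Reactants: 15 2-{3-[2-(benzyloxy)-6-(2-{4-[(6-iodo-2,2-diphenyl-1,3-benzodioxol-4-yl)oxy]phenyl}ethyl)phenoxy]phenyl}ethanol
Product: 16 {3-[2-(benzyloxy)-6-(2-{4-[(6-iodo-2,2-diphenyl-1,3-benzodioxol-4-yl)oxy]phenyl}ethyl)phenoxy]phenyl}acetaldehyde
Conditions: Dess–Martin periodinane, NaHCO3, CH2Cl2, 0 °C to rt; used at once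
Reagents that add atoms: none
Why: Buffered Dess–Martin oxidation stops at the aldehyde under non-basic conditions, which suits the enolisable arylacetaldehyde.

Step 12
Reactants: 16 {3-[2-(benzyloxy)-6-(2-{4-[(6-iodo-2,2-diphenyl-1,3-benzodioxol-4-yl)oxy]phenyl}ethyl)phenoxy]phenyl}acetaldehyde
Product: 17 (S)-configured protected macrocyclic carbinol (the target with the ring-A catechol tied as a diphenylmethylene ketal and the ring-C phenol as a benzyl ether)
Conditions: CrCl2 (20 mol%), valinol-derived chiral oxazoline–sulfonamide ligand L* (22 mol%, antipode as in the assumption), proton sponge (22 mol%), NiCl2·neocuproine (5 mol%), Mn (4 equiv), Cp2ZrCl2 (2 equiv), LiCl (4 equiv), MeCN/THF, rt, slow addition of 16 (final ca. 3 mM); aqueous work-up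
Reagents that add atoms: none
Why: Proposed new method: a catalytic enantioselective Ni/Cr (Nozaki–Hiyama–Kishi) arylation run as a macrocyclisation, in which Ni(0) inserts into the ring-A C–I bond, the aryl group passes to the chiral Cr(III)–sulfonamide complex, the aryl–Cr(III) species adds to the Cr-bound aldehyde, Cp2ZrCl2 releases the alkoxide and Mn(0) returns Cr(III) to Cr(II). The closest known reaction types are the catalyst-controlled asymmetric Ni/Cr macrocyclisation of alkenyl iodides onto aldehydes and the non-asymmetric Cr-mediated addition of aryl iodides to aldehydes; what is new is an aryl iodide in the asymmetric, ring-closing mode. The 18-membered ring is closed in an 18-exo-trig sense by intramolecular 1,2-addition to the C=O group, the carbonyl oxygen ending up exocyclic as the free hydroxyl. The single stereocentre is set by the chiral ligand on chromium (catalyst control, the substrate being achiral), the aryl group being delivered to the Re face of the aldehyde to give the (S)-carbinol. The step needs ring closure over oligomerisation, addition over enolisation of the arylacetaldehyde, and reaction at one ring-A position: slow addition at millimolar concentration and the three pre-formed tethers favour cyclisation, the non-basic aryl–Cr(III) reagent leaves the α-CH2 alone, and the position is fixed by the iodine on the unhindered ring-A carbon para to the central dioxole oxygen.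

Step 13
Reactants: 17 (S)-configured protected macrocyclic carbinol
Product: 18 CNP0333307.1, the (S)-configured target
Conditions: H2 (1 atm), Pd/C, EtOAc/EtOH, rt; stopped at full conversion
Reagents that add atoms: none
Why: Neutral hydrogenolysis should cleave the aryl benzyl ether and both benzhydrylic C–O bonds of the diphenylmethylene ketal much faster than the secondary carbinol C–O bond, and the stereocentre is not touched.

**Compound list**

1 | 5-iodo-1,2,3-trimethoxybenzene | COc1cc(I)cc(OC)c1OC | starting material
2 | 5-iodobenzene-1,2,3-triol | Oc1cc(I)cc(O)c1O | intermediate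
3 | 6-iodo-2,2-diphenyl-1,3-benzodioxol-4-ol | Oc1cc(I)cc2OC(c3ccccc3)(c3ccccc3)Oc12 | intermediate
4 | 4-fluorobenzaldehyde | O=Cc1ccc(F)cc1 | starting material
5 | 4-[(6-iodo-2,2-diphenyl-1,3-benzodioxol-4-yl)oxy]benzaldehyde | O=Cc1ccc(cc1)Oc1cc(I)cc2OC(c3ccccc3)(c3ccccc3)Oc12 | intermediate
6 | {4-[(6-iodo-2,2-diphenyl-1,3-benzodioxol-4-yl)oxy]phenyl}methanol | OCc1ccc(cc1)Oc1cc(I)cc2OC(c3ccccc3)(c3ccccc3)Oc12 | intermediate
7 | 4-[4-(bromomethyl)phenoxy]-6-iodo-2,2-diphenyl-1,3-benzodioxole | BrCc1ccc(cc1)Oc1cc(I)cc2OC(c3ccccc3)(c3ccccc3)Oc12 | intermediate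
8 | {4-[(6-iodo-2,2-diphenyl-1,3-benzodioxol-4-yl)oxy]benzyl}triphenylphosphonium bromide | [Br-].c1ccccc1[P+](c1ccccc1)(c1ccccc1)Cc1ccc(cc1)Oc1cc(I)cc2OC(c3ccccc3)(c3ccccc3)Oc12 | intermediate
9 | 2-fluoro-3-hydroxybenzaldehyde | O=Cc1cccc(O)c1F | starting material
10 | 3-(benzyloxy)-2-fluorobenzaldehyde | O=Cc1cccc(OCc2ccccc2)c1F | intermediate
11 | 2-(3-hydroxyphenyl)ethanol | OCCc1cccc(O)c1 | starting material
12 | 3-(benzyloxy)-2-[3-(2-hydroxyethyl)phenoxy]benzaldehyde | O=Cc1cccc(OCc2ccccc2)c1Oc1cccc(CCO)c1 | intermediate
13 | phosphorus ylide from 8 (not isolated) | c1ccccc1P(c1ccccc1)(c1ccccc1)=Cc1ccc(cc1)Oc1cc(I)cc2OC(c3ccccc3)(c3ccccc3)Oc12 | intermediate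
14 | 2-{3-[2-(benzyloxy)-6-(2-{4-[(6-iodo-2,2-diphenyl-1,3-benzodioxol-4-yl)oxy]phenyl}ethenyl)phenoxy]phenyl}ethanol, E/Z mixture | OCCc1cccc(c1)Oc1c(OCc2ccccc2)cccc1C=Cc1ccc(cc1)Oc1cc(I)cc2OC(c3ccccc3)(c3ccccc3)Oc12 | intermediate
15 | 2-{3-[2-(benzyloxy)-6-(2-{4-[(6-iodo-2,2-diphenyl-1,3-benzodioxol-4-yl)oxy]phenyl}ethyl)phenoxy]phenyl}ethanol | OCCc1cccc(c1)Oc1c(OCc2ccccc2)cccc1CCc1ccc(cc1)Oc1cc(I)cc2OC(c3ccccc3)(c3ccccc3)Oc12 | intermediate
16 | {3-[2-(benzyloxy)-6-(2-{4-[(6-iodo-2,2-diphenyl-1,3-benzodioxol-4-yl)oxy]phenyl}ethyl)phenoxy]phenyl}acetaldehyde | O=CCc1cccc(c1)Oc1c(OCc2ccccc2)cccc1CCc1ccc(cc1)Oc1cc(I)cc2OC(c3ccccc3)(c3ccccc3)Oc12 | intermediate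
17 | (S)-configured protected macrocyclic carbinol: ring-A catechol as 2,2-diphenyl-1,3-dioxole, ring-C phenol as benzyl ether, free secondary alcohol | C1(c2ccccc2)(c2ccccc2)Oc2cc3cc(c2O1)Oc1ccc(cc1)CCc1cccc(OCc2ccccc2)c1Oc1cccc(c1)C[C@@H]3O | intermediate
18 | CNP0333307.1, (S)-configured 18-membered bis(bibenzyl) triphenol carbinol | Oc1cc2cc(c1O)Oc1ccc(cc1)CCc1cccc(O)c1Oc1cccc(c1)C[C@@H]2O | target

**Step count**

Total: 13 steps. Longest linear sequence: 11 steps (steps 1–6 and 9–13, from 5-iodo-1,2,3-trimethoxybenzene).

**Steps most likely to fail**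

1. Step 12 (proposed new method). Intermolecular coupling may outrun ring closure, slow aryl transfer from Ni to Cr may lead to protodeiodination, or the ligand may discriminate the aldehyde faces poorly. Fallback with known chemistry, setting out from 16 and returning at 17: a stoichiometric, achiral Nozaki–Hiyama–Kishi macrocyclisation (CrCl2 in excess, NiCl2 cat., DMSO/THF, rt, slow addition) should give the racemic protected macrocyclic carbinol F1. Dess–Martin oxidation then gives the protected macrocyclic aryl benzyl ketone F2. Corey–Bakshi–Shibata reduction with (R)-Me-CBS and BH3·SMe2 (ring A as the large group, CH2Ar as the small group) should give the (S)-carbinol 17, so the stereocentre is set by reagent-controlled reduction instead of during ring closure.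

2. Step 13. Hydrogenolysis may go on to cleave the benzylic C–OH bond para to the freed phenol, or the ketal may be cleaved incompletely under conditions mild enough to spare the carbinol. Fallback, setting out from 17 and returning at 18: the carbinol is first silylated (TBSCl, imidazole, DMF) to the tert-butyldimethylsilyl ether of the protected macrocycle F3. F3 can then be hydrogenolysed more forcingly (H2, Pd(OH)2/C, EtOAc) to the silyl ether of the triphenol F4, because the bulky silyl ether is not a leaving group on Pd. Buffered fluoride (TBAF/AcOH, THF, 0 °C) then releases 18 without acid that could ionise the p-hydroxybenzylic centre.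

3. Step 8. Substitution at the C–F bond flanked by the formyl and benzyloxy groups may be sluggish, so that attack by the alkoxide of 11 or degradation of the aldehyde in hot carbonate competes. Fallback, setting out from 11 and returning at 12: commercially available 2-bromo-3-hydroxybenzaldehyde is benzylated (BnBr, K2CO3, DMF) to 3-(benzyloxy)-2-bromobenzaldehyde F5. F5 is joined to the phenol of 11 by a copper-catalysed Ullmann diaryl ether coupling (CuI, N,N-dimethylglycine, Cs2CO3, dioxane, 90 °C), which does not depend on SNAr activation and is selective for phenol over aliphatic alcohol.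

**Further compounds**

F1 | step 12 | racemic protected macrocyclic carbinol | C1(c2ccccc2)(c2ccccc2)Oc2cc3cc(c2O1)Oc1ccc(cc1)CCc1cccc(OCc2ccccc2)c1Oc1cccc(c1)CC3O
F2 | step 12 | protected macrocyclic aryl benzyl ketone | C1(c2ccccc2)(c2ccccc2)Oc2cc3cc(c2O1)Oc1ccc(cc1)CCc1cccc(OCc2ccccc2)c1Oc1cccc(c1)CC3=O
F3 | step 13 | tert-butyldimethylsilyl ether of 17 | C1(c2ccccc2)(c2ccccc2)Oc2cc3cc(c2O1)Oc1ccc(cc1)CCc1cccc(OCc2ccccc2)c1Oc1cccc(c1)C[C@@H]3O[Si](C)(C)C(C)(C)C
F4 | step 13 | tert-butyldimethylsilyl ether of 18 | Oc1cc2cc(c1O)Oc1ccc(cc1)CCc1cccc(O)c1Oc1cccc(c1)C[C@@H]2O[Si](C)(C)C(C)(C)C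
F5 | step 8 | 3-(benzyloxy)-2-bromobenzaldehyde | O=Cc1cccc(OCc2ccccc2)c1Br
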